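Eta differs from the west run in two ways: it has less Z, 0.950 equiv against 1.4 equiv, and it runs longer, 2.5 min against a last reading at 50.0 s. The question is how much Q, the species formed on the way to D, outlasts that time.

| setting | west | eta | alpha | gamma | delta |
|---|---|---|---|---|---|
| L | 5.0 × 10⁻⁴ M | 5.0 × 10⁻⁴ M | 5.0 × 10⁻⁴ M | 5.0 × 10⁻⁴ M | 5.0 × 10⁻⁴ M |
| Z | 1.4 equiv | 0.950 equiv | 0.950 equiv | 0.950 equiv | 0.950 equiv |
| J | 1.1 equiv | 1.10 equiv | 1.10 equiv | 1.10 equiv | 1.10 equiv |
| temperature | 30 °C | 30 °C | 120 °C | 90 °C | 60 °C |
| remark | run made earlier |  |  |  |  |
| time |  | 2.5 min | 2.5 min | 2.5 min | 2.5 min |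

west run (percent of the L charged)

| time / s | Q / % | D / % |
|---|---|---|
| 12.0 | 37 | 4 |
| 25.0 | 33 | 12 |
| 30.0 | 30 | 14 |
| 50.0 | 23 | 23 |

(readings scatter by 1.5 percentage points)

- given per volume of solution although it is solid: J
- at the start none of J is in solution
- the earlier runs do not show what temperature does; that part of a forecast is a guess

- which flask leads in amount of Q, in percent of the L charged ("all alike" within 1.5 percentage points) (eta / alpha / gamma / delta / all alike)
- how much Q is there at the end, in percent of the L charged: eta
- how much Q is there at the end, in percent of the L charged: alpha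
- how much Q is there at the end, in percent of the L charged: gamma
- how much Q is there at the end, in percent of the L charged: delta

In the west run Q falls steadily from its first reading to its last, so it can be treated as a pseudo-first-order decay. Its lifetime τ, the time in which Q falls by a factor e, is read from those two readings:

τ = 79.9 s

Counting from the first reading, eta's end lies this many lifetimes away:

n = 1.73

Q = 37 % × e^(−n) = 6.58 %

The weak link is τ itself, carried unchanged to a flask with less Z. If Z feeds the drain of Q, which is an assumption, the lifetime stretches as the Z charge shrinks: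

τ(eta) = 118 s

n = 1.17

Q = 11.5 %

That is the number committed to for eta. Heat is a guess: a factor of 8 on the rate from 30 °C to 60 °C gives delta a lifetime of 14.7 s, so 9.37 lifetimes pass. Delta, and on the same guess gamma and alpha, are therefore put near zero, and eta leads.

The forecast also has eta leading, but with 4 %, less than the reckoning here, on the ground that “the Q + D pool scales to about 30%”, and it gives 0.5 % for delta, 0.2 % for gamma and 0.1 % for alpha.

The flask gives 12.7 % in eta, 0.592 % in delta, 0 % in gamma and 0 % in alpha, so eta leads.

    L + X → Q (k = 2500 /M/s, Ea = 47.0 kJ/mol)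
    X + Z → E (k = 2600 /M/s, Ea = 47.0 kJ/mol)
    Q + E → D (k = 260 /M/s, Ea = 38.0 kJ/mol)
    J ⇌ X, rate k4*(cs4 - [X]) while solid is left; crystals form when [X] > cs4 (solubility = 0.360 mM, k = 0.240 /s)
    L + Q → G (k = 48.0 /M/s, Ea = 57.0 kJ/mol)
    (constants at 60 °C)

Between half time and the end, Q in eta falls from 23.2 % to 12.7 %, a lifetime of 124 s, which is longer than the 79.9 s of the west run and close to the stretched 118 s. A neighbouring flask is like alpha but has 0.380 equiv of Z; the same stretching, applied to the lifetime guessed for delta, gives it 36.8 s, and the count from the first reading leaves 0.871 % of Q. That neighbouring flask ends with 8.94 % of Q, more than the count gives and more than alpha's 0 %, and in it L stands at 0 % and E at 3.77 × 10⁻¹¹ M.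

The runs were generated by integration with made-up constants; noise was put on by code.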